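The numbers in the tables are simulated on assumed constants; noise was put on by code.

**The target.** Follow the target, in percent of the starting material charged, as it climbs and then fades in the birch and larch runs, and turn the flask's settings one at a time.

| flask | starting material | gas phase | remark | time |
|---|---|---|---|---|
| birch | 0.70 M | 34 mM (held) | run made earlier |  |
| larch | 1.1 M | 34 mM (held) | run made earlier |  |
| flask | 0.50 M | 34 mM (held) |  | 25 h |

| run | time / h | target / % |
|---|---|---|
| birch | 0.333 | 28.7 |
| birch | 1.00 | 46.7 |
| birch | 3.00 | 38.8 |
| birch | 10.0 | 9.9 |
| birch | 30.0 | 0.6 |
| larch | 0.333 | 28.8 |
| larch | 1.00 | 54.8 |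
| larch | 3.00 | 56.7 |
| larch | 10.0 | 27.4 |
| larch | 30.0 | 1.3 |

(standard deviation of a reading: 0.3 percentage points)

- time, not beyond 25 h, at which the flask holds most target
- the amount of target, in percent of the starting material charged, at that time

- for target the crystals are counted in
- as a solid, counted per litre of solution: crystals
- at the start none of the gas is dissolved
- the numbers in the tables scatter with a standard deviation of 0.3 percentage points
- reactions considered so far: gas phase <-> dissolved gas; starting material + dissolved gas <-> target; starting material -> side product; crystals <-> target

**Turning time.** Stop at 25 h: the highest readings stand at 1.00 h in birch and 3.00 h in larch, well before that limit, so by hand this setting touches the tail and not the peak. Work the tail with the fraction left: divide the birch readings at 10.0 h and 30.0 h, take the natural logarithm and divide by the hours between, which gives the fading rate 0.140 h⁻¹, a pseudo-first-order constant. Larch gives 0.152 h⁻¹, close within the scatter of such small readings, so take the rate as independent of charge. My own reckoning then lays the flask on birch's tail and carries birch's 9.9 % forward 15.0 h, keeping 12.2 % of it, which as an estimate puts the flask's target at 1.21 % at the end.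

**Turning charge.** Lower the charge to 0.50 M: a first-order view leaves percentages unchanged, but at 3.00 h larch holds 56.7 % and birch 38.8 %, so expect a peak below birch's, by an amount I cannot size.

**The forecast.** The forecast says 47 % (44.5 % to 49.5 %) at 1.35 h (1 h to 1.9 h), reasoning “no crystals form and it should follow birch's percentage curve”, and so it differs from my expectation of less.

**The flask.** The flask peaks at 34.0 % after 0.930 h.

    gas phase ⇌ dissolved gas, rate k1*(csat - [dissolved gas]) (kL = 0.0190 s⁻¹)
    starting material + dissolved gas ⇌ target (K = 13.0 L mol⁻¹, k = 0.0310 L mol⁻¹ s⁻¹)
    starting material → side product (k = 5.20 × 10⁻⁵ s⁻¹)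
    crystals ⇌ target, rate k4*(cs4 - [target]) while solid is left; crystals form when [target] > cs4 (solubility = 0.120 M, k = 0.0120 s⁻¹)

**Reading it.** Shortening birch to 25 h leaves its peak at 47.3 %, whereas changing the charge by itself takes it from 47.3 % to 34.0 %. The largest single effect on the flask's peak is the return of target to starting material and dissolved gas: in the run with that return taken away the peak stands at 93.3 % instead of 34.0 %. The tail still fades as reckoned: against 1.21 %, the flask ends at 1.24 %, and the neighbour charged with 0.20 M, peaking at 28.7 %, ends at 1.22 %.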